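The oxolane is opened at O1–C5, the ring bond flanking the C4 carbinol. With C4 as a ketone, C5 can be a diazo carbon whose rhodium carbenoid is trapped by the C2 benzylic hydroxyl of an open-chain syn aldol adduct. One operation thus forms O1–C5 and closes the ring as a 2,3-cis oxolan-4-one, leaving C2 and C3, set by an auxiliary-controlled syn aldol, untouched. The precursor is the (3S,4S) hydroxy diazoketone 15, its C3 arm masked as a bulky tert-butyldiphenylsilyl ether. Hydride attack anti to the C2 and C3 substituents then sets C4; desilylation and veratroylation of the primary hydroxyl complete the target.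

Key step: step 9

Remark on the chemistry: the target is read as the all-cis (2S,3R,4S) oxolane (aryl, ester arm and hydroxyl on one face). Ring compounds are numbered O1, C2 (aryl), C3, C4, C5 throughout. The (S)-configured auxiliary and a syn aldol lead to exactly this series.

Step 1
Reactants: 1 methyl 3-hydroxypropanoate
Product: 2 methyl 3-[(tert-butyldiphenylsilyl)oxy]propanoate
Conditions: TBDPSCl, imidazole, DMF, 0 °C → rt
Reagents that add atoms: tert-butyl(chloro)diphenylsilane (TBDPSCl), CC(C)(C)[Si](Cl)(c1ccccc1)c1ccccc1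
Why: Imidazole-promoted silylation of an unhindered primary alcohol is routine, and the bulky, acid-stable silyl group should survive every later step and shield the arm oxygen in the key step.

Step 2
Reactants: 2 methyl 3-[(tert-butyldiphenylsilyl)oxy]propanoate
Product: 3 3-[(tert-butyldiphenylsilyl)oxy]propanoic acid
Conditions: LiOH, THF/H2O, 0 °C → rt; then 1 M HCl to pH 3
Reagents that add atoms: lithium hydroxide, [Li+].[OH-]
Why: Saponification of a methyl ester by acyl–oxygen cleavage should proceed cleanly in the cold, where the silyl ether is stable and β-elimination from the ester is negligible.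

Step 3
Reactants: 3 3-[(tert-butyldiphenylsilyl)oxy]propanoic acid; 4 (S)-4-benzyl-1,3-oxazolidin-2-one
Product: 6 (S)-4-benzyl-3-{3-[(tert-butyldiphenylsilyl)oxy]propanoyl}-1,3-oxazolidin-2-one, via mixed pivalic anhydride 5 (not isolated)
Conditions: PivCl, Et3N, THF, −20 °C; then 4, LiCl, −20 °C → rt
Reagents that add atoms: none
Why: In this one-pot mixed-anhydride N-acylation the LiCl/Et3N-activated oxazolidinone should attack the less hindered acyl carbon of the pivalic anhydride, which avoids strong base and an acid chloride.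

Step 4
Reactants: 6 (S)-4-benzyl-3-{3-[(tert-butyldiphenylsilyl)oxy]propanoyl}-1,3-oxazolidin-2-one; 7 3,4-dimethoxybenzaldehyde
Product: 9 (4S)-4-benzyl-3-[(2S,3S)-2-{[(tert-butyldiphenylsilyl)oxy]methyl}-3-(3,4-dimethoxyphenyl)-3-hydroxypropanoyl]-1,3-oxazolidin-2-one (syn aldol adduct), via Z boron enolate 8 (not isolated)
Conditions: Bu2BOTf, i-Pr2NEt, CH2Cl2, −78 → 0 °C; 7, −78 → 0 °C; then pH 7 buffer, MeOH, H2O2, 0 °C
Reagents that add atoms: none
Why: In this Evans syn aldol the Z boron enolate reacts through a chair Zimmerman–Traxler transition state with the auxiliary carbonyl turned away, so the aldehyde adds to the enolate face remote from the benzyl group and both new centres (2S and 3S, syn) are set by the auxiliary; covalent boron enolates of β-silyloxy carbonyl compounds should not eliminate at these temperatures.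

Step 5
Reactants: 9 the syn aldol adduct
Product: 10 (4S)-4-benzyl-3-[(2S,3S)-2-{[(tert-butyldiphenylsilyl)oxy]methyl}-3-(3,4-dimethoxyphenyl)-3-[(triethylsilyl)oxy]propanoyl]-1,3-oxazolidin-2-one
Conditions: TESOTf, 2,6-lutidine, CH2Cl2, −78 → 0 °C
Reagents that add atoms: triethylsilyl trifluoromethanesulfonate (TESOTf), CC[Si](CC)(CC)OS(=O)(=O)C(F)(F)F
Why: Silylation of the benzylic hydroxyl should block retro-aldol cleavage during auxiliary removal and O-acylation or lactonisation during carboxyl activation, and the triethylsilyl ether can later be cleaved without touching the tert-butyldiphenylsilyl ether.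

Step 6
Reactants: 10 the bis-silylated imide
Product: 12 (2S,3S)-2-{[(tert-butyldiphenylsilyl)oxy]methyl}-3-(3,4-dimethoxyphenyl)-3-[(triethylsilyl)oxy]propanoic acid, via peroxy acid 11 (not isolated)
Conditions: LiOH, H2O2, THF/H2O (3:1), 0 °C; then Na2SO3; 1 M HCl to pH 4, 0 °C
Reagents that add atoms: hydrogen peroxide (as LiOOH), OO
Why: Hydroperoxide-mediated hydrolysis of the N-acyl oxazolidinone should attack the exocyclic carbonyl selectively and, being only weakly basic, leave the α-centre and both silyl ethers intact; sulfite reduces the peroxy acid and the auxiliary is recovered.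

Step 7
Reactants: 12 the silyl-protected acid
Product: 14 (3S,4S)-3-{[(tert-butyldiphenylsilyl)oxy]methyl}-1-diazo-4-(3,4-dimethoxyphenyl)-4-[(triethylsilyl)oxy]butan-2-one, via mixed carbonic anhydride 13 (not isolated)
Conditions: i-BuOCOCl, N-methylmorpholine, THF, −20 °C; then CH2N2 (ethereal solution, excess), −20 → 0 °C
Reagents that add atoms: diazomethane, C=[N+]=[N-]
Why: Acylation of diazomethane by a mixed carbonic anhydride (the first stage of an Arndt–Eistert sequence) should give the terminal α-diazoketone under nearly neutral conditions that do not epimerise the α-centre or disturb the silyl ethers.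

Step 8
Reactants: 14 the triethylsilyl-protected diazoketone
Product: 15 (3S,4S)-3-{[(tert-butyldiphenylsilyl)oxy]methyl}-1-diazo-4-(3,4-dimethoxyphenyl)-4-hydroxybutan-2-one (syn hydroxy diazoketone)
Conditions: HF·pyridine, pyridine (excess), THF, 0 °C
Reagents that add atoms: none
Why: Pyridine-buffered fluoride-mediated desilylation should cleave the labile triethylsilyl ether selectively, since the tert-butyldiphenylsilyl ether is orders of magnitude slower and the buffered medium should be too weakly acidic to protonate the diazo carbon.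

Step 9
Reactants: 15 the syn hydroxy diazoketone
Product: 16 (2S,3S)-3-{[(tert-butyldiphenylsilyl)oxy]methyl}-2-(3,4-dimethoxyphenyl)oxolan-4-one (2,3-cis)
Conditions: Rh2(OAc)4 (1 mol %), CH2Cl2, 4 Å MS, rt, slow addition of 15 at high dilution
Reagents that add atoms: none
Why: Rh2(OAc)4 expels N2 from the diazoketone to give an electrophilic rhodium carbenoid at C5; the C2 hydroxyl oxygen adds to it to give a five-membered oxonium ylide, and a proton shift with release of the catalyst completes a formal O–H insertion, the known route from 1-diazo-4-hydroxybutan-2-ones to oxolan-3-ones. The ring closes in a 5-exo fashion, the oxygen attacking the trigonal carbenoid carbon whose Rh=C bond stays outside the ring. No stereocentre is created, and C2 and C3 are spectators, so the syn aldol relationship of 15 is carried over as the 2,3-cis relationship of 16. The step needs chemoselectivity for the hydroxyl over the electron-rich arene (Buchner-type cycloaddition or aromatic substitution), the silyl ether oxygen and C–H bonds: the free hydroxyl is the most nucleophilic site and sits 1,5 to the carbenoid carbon, the only other atoms at that distance are the shielded silyl ether oxygen and the aryl ipso carbon, so no 1,5 C–H insertion channel exists, and the acetate-ligated, moderately electrophilic catalyst favours ylide formation. Slow addition at high dilution should suppress intermolecular insertion and carbene dimerisation, and 16 is carried forward at once to avoid epimerisation at C3.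

Step 10
Reactants: 16 the 2,3-cis oxolan-4-one
Product: 17 (2S,3R,4S)-3-{[(tert-butyldiphenylsilyl)oxy]methyl}-2-(3,4-dimethoxyphenyl)oxolan-4-ol (all-cis)
Conditions: LiBH(s-Bu)3, THF, −78 °C; then NaOH, H2O2, 0 °C
Reagents that add atoms: none
Why: In this bulky trialkylborohydride reduction the C2 aryl and C3 silyloxymethyl groups occupy one face of the ketone, so hydride should enter from the open face and place the new C4 hydroxyl cis to both (4S); the low temperature and low basicity of the reagent should preserve C3.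

Step 11
Reactants: 17 the all-cis silyl ether alcohol
Product: 18 (2S,3R,4S)-2-(3,4-dimethoxyphenyl)-3-(hydroxymethyl)oxolan-4-ol
Conditions: Bu4NF, AcOH, THF, 0 °C → rt
Reagents that add atoms: none
Why: Fluoride-mediated cleavage of the primary silyl ether is driven by Si–F bond formation, and acetic acid buffering keeps the medium non-basic so that the benzylic ether ring and the stereocentres should be unaffected.

Step 12
Reactants: 18 the diol; 19 3,4-dimethoxybenzoyl chloride
Product: 20 [(2S,3R,4S)-2-(3,4-dimethoxyphenyl)-4-hydroxyoxolan-3-yl]methyl 3,4-dimethoxybenzoate (target)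
Conditions: 19 (1.05 equiv), 2,4,6-collidine, CH2Cl2, −40 → 0 °C
Reagents that add atoms: none
Why: Acylation with an aroyl chloride and a hindered pyridine base should discriminate kinetically between the unhindered primary hydroxyl and the secondary C4 hydroxyl flanked by a cis substituent, and the primary ester is also the thermodynamically preferred one.

Compound list
1 | methyl 3-hydroxypropanoate | COC(=O)CCO | starting material
2 | methyl 3-[(tert-butyldiphenylsilyl)oxy]propanoate | COC(=O)CCO[Si](c1ccccc1)(c1ccccc1)C(C)(C)C | intermediate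
3 | 3-[(tert-butyldiphenylsilyl)oxy]propanoic acid | OC(=O)CCO[Si](c1ccccc1)(c1ccccc1)C(C)(C)C | intermediate
4 | (S)-4-benzyl-1,3-oxazolidin-2-one | O=C1N[C@@H](Cc2ccccc2)CO1 | starting material
5 | mixed pivalic anhydride of 3 (formed in the flask) | CC(C)(C)C(=O)OC(=O)CCO[Si](c1ccccc1)(c1ccccc1)C(C)(C)C | intermediate
6 | (S)-4-benzyl-3-{3-[(tert-butyldiphenylsilyl)oxy]propanoyl}-1,3-oxazolidin-2-one | O=C(CCO[Si](c1ccccc1)(c1ccccc1)C(C)(C)C)N1[C@@H](Cc2ccccc2)COC1=O | intermediate
7 | 3,4-dimethoxybenzaldehyde (veratraldehyde) | COc1ccc(C=O)cc1OC | starting material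
8 | (Z)-dibutylboron enolate of 6 (formed in the flask) | CCCCB(CCCC)O/C(=C\CO[Si](c1ccccc1)(c1ccccc1)C(C)(C)C)N1[C@@H](Cc2ccccc2)COC1=O | intermediate
9 | (4S)-4-benzyl-3-[(2S,3S)-2-{[(tert-butyldiphenylsilyl)oxy]methyl}-3-(3,4-dimethoxyphenyl)-3-hydroxypropanoyl]-1,3-oxazolidin-2-one (syn aldol adduct) | O=C([C@@H](CO[Si](c1ccccc1)(c1ccccc1)C(C)(C)C)[C@H](O)c1ccc(OC)c(OC)c1)N1[C@@H](Cc2ccccc2)COC1=O | intermediate
10 | (4S)-4-benzyl-3-[(2S,3S)-2-{[(tert-butyldiphenylsilyl)oxy]methyl}-3-(3,4-dimethoxyphenyl)-3-[(triethylsilyl)oxy]propanoyl]-1,3-oxazolidin-2-one | O=C([C@@H](CO[Si](c1ccccc1)(c1ccccc1)C(C)(C)C)[C@H](O[Si](CC)(CC)CC)c1ccc(OC)c(OC)c1)N1[C@@H](Cc2ccccc2)COC1=O | intermediate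
11 | (2S,3S)-2-{[(tert-butyldiphenylsilyl)oxy]methyl}-3-(3,4-dimethoxyphenyl)-3-[(triethylsilyl)oxy]propaneperoxoic acid (formed in the flask) | OOC(=O)[C@@H](CO[Si](c1ccccc1)(c1ccccc1)C(C)(C)C)[C@H](O[Si](CC)(CC)CC)c1ccc(OC)c(OC)c1 | intermediate
12 | (2S,3S)-2-{[(tert-butyldiphenylsilyl)oxy]methyl}-3-(3,4-dimethoxyphenyl)-3-[(triethylsilyl)oxy]propanoic acid | OC(=O)[C@@H](CO[Si](c1ccccc1)(c1ccccc1)C(C)(C)C)[C@H](O[Si](CC)(CC)CC)c1ccc(OC)c(OC)c1 | intermediate
13 | isobutyl carbonic mixed anhydride of 12 (formed in the flask) | CC(C)COC(=O)OC(=O)[C@@H](CO[Si](c1ccccc1)(c1ccccc1)C(C)(C)C)[C@H](O[Si](CC)(CC)CC)c1ccc(OC)c(OC)c1 | intermediate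
14 | (3S,4S)-3-{[(tert-butyldiphenylsilyl)oxy]methyl}-1-diazo-4-(3,4-dimethoxyphenyl)-4-[(triethylsilyl)oxy]butan-2-one | [N-]=[N+]=CC(=O)[C@@H](CO[Si](c1ccccc1)(c1ccccc1)C(C)(C)C)[C@H](O[Si](CC)(CC)CC)c1ccc(OC)c(OC)c1 | intermediate
15 | (3S,4S)-3-{[(tert-butyldiphenylsilyl)oxy]methyl}-1-diazo-4-(3,4-dimethoxyphenyl)-4-hydroxybutan-2-one (syn) | [N-]=[N+]=CC(=O)[C@@H](CO[Si](c1ccccc1)(c1ccccc1)C(C)(C)C)[C@H](O)c1ccc(OC)c(OC)c1 | intermediate
16 | (2S,3S)-3-{[(tert-butyldiphenylsilyl)oxy]methyl}-2-(3,4-dimethoxyphenyl)oxolan-4-one (2,3-cis) | CC(C)(C)[Si](c1ccccc1)(c1ccccc1)OC[C@@H]1C(=O)CO[C@@H]1c1ccc(OC)c(OC)c1 | intermediate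
17 | (2S,3R,4S)-3-{[(tert-butyldiphenylsilyl)oxy]methyl}-2-(3,4-dimethoxyphenyl)oxolan-4-ol (all-cis) | CC(C)(C)[Si](c1ccccc1)(c1ccccc1)OC[C@@H]1[C@H](O)CO[C@@H]1c1ccc(OC)c(OC)c1 | intermediate
18 | (2S,3R,4S)-2-(3,4-dimethoxyphenyl)-3-(hydroxymethyl)oxolan-4-ol | OC[C@@H]1[C@H](O)CO[C@@H]1c1ccc(OC)c(OC)c1 | intermediate
19 | 3,4-dimethoxybenzoyl chloride (veratroyl chloride) | COc1ccc(C(Cl)=O)cc1OC | starting material
20 | [(2S,3R,4S)-2-(3,4-dimethoxyphenyl)-4-hydroxyoxolan-3-yl]methyl 3,4-dimethoxybenzoate | COc1ccc(C(=O)OC[C@@H]2[C@H](O)CO[C@@H]2c2ccc(OC)c(OC)c2)cc1OC | target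

Total step count: 12. Longest linear sequence: 12 steps (1 → 20).

Steps most likely to fail

Step 9. The carbenoid may be diverted to the electron-rich arene (cycloaddition with ring expansion or aromatic substitution), or the cis ketone may epimerise at C3 or lose silanol on handling. The fallback sets out from 15 and comes back at 16 without a carbenoid. One equivalent of 48% aqueous HBr in Et2O at −30 °C protonates the diazo carbon, and bromide displaces N2 to give (3S,4S)-1-bromo-3-{[(tert-butyldiphenylsilyl)oxy]methyl}-4-(3,4-dimethoxyphenyl)-4-hydroxybutan-2-one F1. Ag2O in CH2Cl2 then closes O1–C5 by an intramolecular Williamson-type O-alkylation (5-exo-tet) to give 16. Exposure to HBr must stay short and cold because the benzylic alcohol is acid-sensitive.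

Step 8. Protonation of the diazo carbon followed by capture by fluoride, or partial loss of the tert-butyldiphenylsilyl group, may erode the diazoketone during desilylation. The fallback sets out from 9 and comes back at 15, with no silyl ether to cleave next to the diazo group. LiOH/H2O2 (then Na2SO3) removes the auxiliary from the unprotected adduct through the peroxy acid (2S,3S)-2-{[(tert-butyldiphenylsilyl)oxy]methyl}-3-(3,4-dimethoxyphenyl)-3-hydroxypropaneperoxoic acid F2 to give the hydroxy acid (2S,3S)-2-{[(tert-butyldiphenylsilyl)oxy]methyl}-3-(3,4-dimethoxyphenyl)-3-hydroxypropanoic acid F3. At −20 °C i-BuOCOCl and N-methylmorpholine should activate the carboxylate selectively, since O-acylation of the hindered secondary alcohol and four-membered lactonisation are slow. The resulting isobutyl carbonic mixed anhydride of the hydroxy acid F4 is quenched with CH2N2 to give 15 directly.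

Step 7. The hindered mixed anhydride may be attacked at the carbonate carbonyl, returning the carboxylate, which diazomethane then converts into the methyl ester. The fallback sets out from 12 and comes back at 14 by building the diazo group through diazo transfer. Coupling with MeNHOMe·HCl (EDC, i-Pr2NEt) gives the amide (2S,3S)-2-{[(tert-butyldiphenylsilyl)oxy]methyl}-3-(3,4-dimethoxyphenyl)-N-methoxy-N-methyl-3-[(triethylsilyl)oxy]propanamide F5. MeMgBr in THF converts it into the methyl ketone (3S,4S)-3-{[(tert-butyldiphenylsilyl)oxy]methyl}-4-(3,4-dimethoxyphenyl)-4-[(triethylsilyl)oxy]butan-2-one F6. Kinetic deprotonation at the methyl group with LiN(SiMe3)2 at −78 °C and trapping with 2,2,2-trifluoroethyl trifluoroacetate gives the trifluoroacetyl diketone (5S,6S)-5-{[(tert-butyldiphenylsilyl)oxy]methyl}-6-(3,4-dimethoxyphenyl)-1,1,1-trifluoro-6-[(triethylsilyl)oxy]hexane-2,4-dione F7. Detrifluoroacetylative diazo transfer with MsN3 and Et3N in aqueous MeCN then gives 14.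

Further compounds
F1 | step 9 | (3S,4S)-1-bromo-3-{[(tert-butyldiphenylsilyl)oxy]methyl}-4-(3,4-dimethoxyphenyl)-4-hydroxybutan-2-one | BrCC(=O)[C@@H](CO[Si](c1ccccc1)(c1ccccc1)C(C)(C)C)[C@H](O)c1ccc(OC)c(OC)c1
F2 | step 8 | (2S,3S)-2-{[(tert-butyldiphenylsilyl)oxy]methyl}-3-(3,4-dimethoxyphenyl)-3-hydroxypropaneperoxoic acid | OOC(=O)[C@@H](CO[Si](c1ccccc1)(c1ccccc1)C(C)(C)C)[C@H](O)c1ccc(OC)c(OC)c1
F3 | step 8 | (2S,3S)-2-{[(tert-butyldiphenylsilyl)oxy]methyl}-3-(3,4-dimethoxyphenyl)-3-hydroxypropanoic acid | OC(=O)[C@@H](CO[Si](c1ccccc1)(c1ccccc1)C(C)(C)C)[C@H](O)c1ccc(OC)c(OC)c1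
F4 | step 8 | isobutyl carbonic mixed anhydride of F3 | CC(C)COC(=O)OC(=O)[C@@H](CO[Si](c1ccccc1)(c1ccccc1)C(C)(C)C)[C@H](O)c1ccc(OC)c(OC)c1
F5 | step 7 | (2S,3S)-2-{[(tert-butyldiphenylsilyl)oxy]methyl}-3-(3,4-dimethoxyphenyl)-N-methoxy-N-methyl-3-[(triethylsilyl)oxy]propanamide | CON(C)C(=O)[C@@H](CO[Si](c1ccccc1)(c1ccccc1)C(C)(C)C)[C@H](O[Si](CC)(CC)CC)c1ccc(OC)c(OC)c1
F6 | step 7 | (3S,4S)-3-{[(tert-butyldiphenylsilyl)oxy]methyl}-4-(3,4-dimethoxyphenyl)-4-[(triethylsilyl)oxy]butan-2-one | CC(=O)[C@@H](CO[Si](c1ccccc1)(c1ccccc1)C(C)(C)C)[C@H](O[Si](CC)(CC)CC)c1ccc(OC)c(OC)c1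
F7 | step 7 | (5S,6S)-5-{[(tert-butyldiphenylsilyl)oxy]methyl}-6-(3,4-dimethoxyphenyl)-1,1,1-trifluoro-6-[(triethylsilyl)oxy]hexane-2,4-dione | FC(F)(F)C(=O)CC(=O)[C@@H](CO[Si](c1ccccc1)(c1ccccc1)C(C)(C)C)[C@H](O[Si](CC)(CC)CC)c1ccc(OC)c(OC)c1
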